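**Strategy.** The heterocycle O1–C2–C3–C4, fused to ring A through C4a and C8a, is taken apart as a hetero-[4+2] adduct. The diene is an A-ring ortho-quinone methide (O1=C8a–C4a=C4, with C4 already oxygenated as a methyl ether). The dienophile is a C2=C3 enol ester carrying ring B on C2 and the future 3-OH on C3. One chiral-acid-catalysed cycloaddition should therefore close the pyran ring, form O1–C2 and C3–C4, and set the 2,3-trans pair with C4 at the alcohol oxidation level. Its precursors are the diprenylated, MOM-protected salicylaldehyde dimethyl acetal (made in the flask) and the (E)-enol acetate of the prenylated B-ring arylacetaldehyde. Four routine steps then unveil the dihydroflavonol.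

Key step: step 9

Remark: prenyl = 3-methylbut-2-en-1-yl; ring atoms carry flavan numbers. The target is (2R,3R). Cycloadduct 15 has the same spatial arrangement at C2 and C3 but is named 3S because the CIP priorities at C3 change while C4 is sp3.

Assumption: the sense of induction of the chiral acid cannot be predicted with certainty. The catalyst enantiomer is chosen by a test reaction to deliver (2R,3S)-15.

Design notes: the (E) geometry of the enol ester is fixed through an (E)-alkenylboron compound and not by enolisation. The acetal is generated over sieves with the same chiral acid, so that methanol cannot build up and no second, stronger acid meets the C8-prenyl/phenol pair.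

Step 1
Reactants: 1 2,4-dihydroxybenzaldehyde
Product: 2 2-hydroxy-4-(methoxymethoxy)benzaldehyde
Conditions: MOMCl (1.1 equiv), K2CO3, acetone, 0 °C → rt
Reagents that add atoms: chloromethyl methyl ether (MOMCl), COCCl
Why: Williamson-type O-alkylation that should be selective for the 4-OH, because the 2-OH is held in a hydrogen bond to the aldehyde and is the less acidic and less nucleophilic of the two.

Step 2
Reactants: 2 2-hydroxy-4-(methoxymethoxy)benzaldehyde
Product: 3 2-hydroxy-3,5-diiodo-4-(methoxymethoxy)benzaldehyde
Conditions: NIS (2.3 equiv), DMF, 0 °C → rt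
Reagents that add atoms: N-iodosuccinimide, O=C1CCC(=O)N1I
Why: Electrophilic aromatic iodination; C3 and C5 are the only positions ortho/para to the free phenol (C6 is meta to both oxygens), and the non-acidic conditions should spare the MOM ether.

Step 3
Reactants: 3 2-hydroxy-3,5-diiodo-4-(methoxymethoxy)benzaldehyde; 4 prenylboronic acid pinacol ester (2.6 equiv)
Product: 5 2-hydroxy-4-(methoxymethoxy)-3,5-diprenylbenzaldehyde
Conditions: Pd-PEPPSI-IPent (4 mol %), aq KOH (5 M), THF, 65 °C
Reagents that add atoms: none
Why: Twofold Suzuki–Miyaura coupling of an allylic boronate, where the bulky NHC–palladium catalyst is known to favour the α (linear prenyl) product and to accept di-ortho-substituted halides; phenoxide, aldehyde and MOM ether should tolerate the aqueous base.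

Step 4
Reactants: 6 3-bromo-4-hydroxybenzaldehyde
Product: 7 3-bromo-4-(methoxymethoxy)benzaldehyde
Conditions: MOMCl (1.2 equiv), K2CO3, acetone, rt
Reagents that add atoms: chloromethyl methyl ether (MOMCl), COCCl
Why: Williamson-type O-alkylation of the only phenol, which installs a strongly donating and base-stable para-alkoxy group for the later cycloaddition.

Step 5
Reactants: 7 3-bromo-4-(methoxymethoxy)benzaldehyde; 4 prenylboronic acid pinacol ester (1.4 equiv)
Product: 8 4-(methoxymethoxy)-3-prenylbenzaldehyde
Conditions: Pd-PEPPSI-IPent (2 mol %), aq KOH (5 M), THF, 65 °C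
Reagents that add atoms: none
Why: Suzuki–Miyaura coupling with the same α-selective catalyst system, so the bromide should be replaced by a linear prenyl group, and the electron-rich aldehyde is expected to resist the biphasic base.

Step 6
Reactants: 8 4-(methoxymethoxy)-3-prenylbenzaldehyde
Product: 9 2-{(E)-2-[4-(methoxymethoxy)-3-prenylphenyl]ethenyl}-4,4,5,5-tetramethyl-1,3,2-dioxaborolane
Conditions: CH2(Bpin)2 (1.2 equiv), LiTMP (1.2 equiv, from TMP and n-BuLi), THF, 0 °C; then 8, −78 °C → rt
Reagents that add atoms: bis(pinacolato)borylmethane, CC1(C)OB(CB2OC(C)(C)C(C)(C)O2)OC1(C)C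
Why: Boron–Wittig olefination, in which the α-boryl carbanion adds to the aldehyde and syn B–O elimination gives the 1,2-disubstituted alkenylboronate with the (E) geometry this reaction is known to favour for aldehydes.

Step 7
Reactants: 9 2-{(E)-2-[4-(methoxymethoxy)-3-prenylphenyl]ethenyl}-4,4,5,5-tetramethyl-1,3,2-dioxaborolane
Product: 10 potassium (E)-trifluoro{2-[4-(methoxymethoxy)-3-prenylphenyl]ethenyl}borate
Conditions: KHF2 (aq, 4 equiv), MeOH, rt; precipitation from acetone/Et2O
Reagents that add atoms: potassium hydrogen difluoride, F.[F-].[K+]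
Why: Standard exchange of a pinacol boronate for the trifluoroborate salt with retention of alkene geometry, which gives the coupling partner best precedented for the next step.

Step 8
Reactants: 10 potassium (E)-trifluoro{2-[4-(methoxymethoxy)-3-prenylphenyl]ethenyl}borate
Product: 11 (E)-2-[4-(methoxymethoxy)-3-prenylphenyl]ethenyl acetate
Conditions: AcOH (3 equiv), CuBr (10 mol %), DMAP (20 mol %), 4 Å MS, O2 (1 atm), MeCN, 40 °C
Reagents that add atoms: acetic acid, CC(=O)O
Why: Chan–Lam–Evans-type oxidative copper-catalysed C–O coupling of an alkenyltrifluoroborate with a carboxylic acid, which proceeds with retention of geometry and should give the (E)-enol acetate only.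

Step 9
Reactants: 5 2-hydroxy-4-(methoxymethoxy)-3,5-diprenylbenzaldehyde; 12 trimethyl orthoformate (1.5 equiv); 11 (E)-2-[4-(methoxymethoxy)-3-prenylphenyl]ethenyl acetate (1.5 equiv)
Product: 15 (2R,3S,4R)-4-methoxy-7-(methoxymethoxy)-2-[4-(methoxymethoxy)-3-prenylphenyl]-6,8-diprenylchroman-3-yl acetate, via dimethyl acetal 13 (not isolated), via ortho-quinone methide 14 (not isolated)
Conditions: TRIP (10 mol %; the antipode that gives (2R,3S)-15), 5 Å MS, PhMe, rt (acetal formation); then 11, −20 → 0 °C; Et3N quench
Reagents that add atoms: none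
Why: Proposed new method: the chiral phosphoric acid should ionise acetal 13 to the hydrogen-bonded 4-methoxy ortho-quinone methide/oxocarbenium pair 14, whose C4 is attacked by the acetoxy-bearing carbon of 11 while the developing para-alkoxybenzylic cation at C2 is captured by O1 in a concerted but asynchronous inverse-demand hetero-Diels–Alder reaction; the closest known reaction types are phosphoric-acid-catalysed [4+2] cycloadditions of ortho-quinone methides with styrenes and Lewis-acid additions of salicylaldehyde acetals to alkenes giving 4-alkoxychromans, whereas enol esters of arylacetaldehydes are untested 2π partners. The single new ring (O1–C2–C3–C4–C4a–C8a) is closed intermolecularly as a [4+2] annulation, C3–C4 forming first and O1–C2 second. C2 and C3 are set relative to each other by suprafacial addition across the (E)-alkene (aryl and acetoxy end up trans) and in the absolute sense by the chiral phosphate, which holds the diene through the phenolic O–H and shields one face; C4 follows from the exo/endo approach, is expected to settle as the all-equatorial epimer, and is erased in step 12. The step needs flavan and not isoflavan regiochemistry, which the 4-alkoxyaryl group should secure by stabilising positive charge at C2 far better than the acyloxy group could at C3, and it needs selectivity for the styrenyl enol ester over the three prenyl alkenes, which its higher nucleophilicity, its excess and the low temperature should provide. The weak acid and the sieves are chosen so that neither the MOM ethers nor the C8-prenyl/phenol pair (chroman formation) should react.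

Step 10
Reactants: 15 (2R,3S,4R)-4-methoxy-7-(methoxymethoxy)-2-[4-(methoxymethoxy)-3-prenylphenyl]-6,8-diprenylchroman-3-yl acetate
Product: 16 (2R,3S,4R)-4-methoxy-7-(methoxymethoxy)-2-[4-(methoxymethoxy)-3-prenylphenyl]-6,8-diprenylchroman-3-ol
Conditions: K2CO3 (0.3 equiv), MeOH, 0 °C → rt
Reagents that add atoms: none
Why: Base-catalysed transesterification (Zemplén-type methanolysis); no carbonyl is present, so C2 and C3 cannot epimerise, and removing the ester first avoids acetoxonium participation at C4 in the next step.

Step 11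
Reactants: 16 (2R,3S,4R)-4-methoxy-7-(methoxymethoxy)-2-[4-(methoxymethoxy)-3-prenylphenyl]-6,8-diprenylchroman-3-ol
Product: 17 (2R,3S,4R)-7-(methoxymethoxy)-2-[4-(methoxymethoxy)-3-prenylphenyl]-6,8-diprenylchroman-3,4-diol (C4 epimer equally usable)
Conditions: PPTS (0.2 equiv), THF/H2O (3:1), 40 °C
Reagents that add atoms: water, O
Why: SN1 solvolysis; C4 is benzylic with an ortho (O1) and a para (O7) oxygen and should ionise under acid too weak to cleave aryl MOM ethers or to cyclise prenyl groups, and water captures the cation without touching C2 or C3.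

Step 12
Reactants: 17 (2R,3S,4R)-7-(methoxymethoxy)-2-[4-(methoxymethoxy)-3-prenylphenyl]-6,8-diprenylchroman-3,4-diol
Product: 18 (2R,3R)-3-hydroxy-7-(methoxymethoxy)-2-[4-(methoxymethoxy)-3-prenylphenyl]-6,8-diprenylchroman-4-one
Conditions: activated MnO2 (15 equiv), CH2Cl2, rt
Reagents that add atoms: none
Why: Chemoselective manganese dioxide oxidation of the electron-rich benzylic C4 carbinol in preference to the unactivated C3 carbinol, under neutral conditions that should leave C2, C3 and the prenyl groups untouched while removing the C4 stereocentre.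

Step 13
Reactants: 18 (2R,3R)-3-hydroxy-7-(methoxymethoxy)-2-[4-(methoxymethoxy)-3-prenylphenyl]-6,8-diprenylchroman-4-one
Product: 19 lespeflorin B3, (2R,3R)-3,7-dihydroxy-2-(4-hydroxy-3-prenylphenyl)-6,8-diprenylchroman-4-one
Conditions: 3 M aq HCl/MeOH (1:5), rt → 40 °C, stopped at full conversion
Reagents that add atoms: none
Why: Acid-catalysed acetal exchange with methanol (MOM cleavage), the usual unmasking of ortho-prenylated flavonoid phenols at a temperature where hydroalkoxylation of the prenyl groups is slow; the 2,3-trans dihydroflavonol is the thermodynamic epimer and should persist.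

**Compound list**

1 | 2,4-dihydroxybenzaldehyde | O=Cc1ccc(O)cc1O | starting material
2 | 2-hydroxy-4-(methoxymethoxy)benzaldehyde | O=Cc1ccc(OCOC)cc1O | intermediate
3 | 2-hydroxy-3,5-diiodo-4-(methoxymethoxy)benzaldehyde | O=Cc1cc(I)c(OCOC)c(I)c1O | intermediate
4 | prenylboronic acid pinacol ester | CC(C)=CCB1OC(C)(C)C(C)(C)O1 | starting material
5 | 2-hydroxy-4-(methoxymethoxy)-3,5-diprenylbenzaldehyde | O=Cc1cc(CC=C(C)C)c(OCOC)c(CC=C(C)C)c1O | intermediate
6 | 3-bromo-4-hydroxybenzaldehyde | O=Cc1ccc(O)c(Br)c1 | starting material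
7 | 3-bromo-4-(methoxymethoxy)benzaldehyde | O=Cc1ccc(OCOC)c(Br)c1 | intermediate
8 | 4-(methoxymethoxy)-3-prenylbenzaldehyde | O=Cc1ccc(OCOC)c(CC=C(C)C)c1 | intermediate
9 | 2-{(E)-2-[4-(methoxymethoxy)-3-prenylphenyl]ethenyl}-4,4,5,5-tetramethyl-1,3,2-dioxaborolane | CC(C)=CCc1cc(/C=C/B2OC(C)(C)C(C)(C)O2)ccc1OCOC | intermediate
10 | potassium (E)-trifluoro{2-[4-(methoxymethoxy)-3-prenylphenyl]ethenyl}borate | CC(C)=CCc1cc(/C=C/[B-](F)(F)F)ccc1OCOC.[K+] | intermediate
11 | (E)-2-[4-(methoxymethoxy)-3-prenylphenyl]ethenyl acetate | CC(C)=CCc1cc(/C=C/OC(C)=O)ccc1OCOC | intermediate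
12 | trimethyl orthoformate | COC(OC)OC | starting material
13 | 2-hydroxy-4-(methoxymethoxy)-3,5-diprenylbenzaldehyde dimethyl acetal (not isolated) | COC(OC)c1cc(CC=C(C)C)c(OCOC)c(CC=C(C)C)c1O | intermediate
14 | (E)-6-(methoxymethylidene)-3-(methoxymethoxy)-2,4-diprenylcyclohexa-2,4-dien-1-one, the 4-methoxy ortho-quinone methide (not isolated) | CO/C=C1\C=C(CC=C(C)C)C(OCOC)=C(CC=C(C)C)C1=O | intermediate
15 | (2R,3S,4R)-4-methoxy-7-(methoxymethoxy)-2-[4-(methoxymethoxy)-3-prenylphenyl]-6,8-diprenylchroman-3-yl acetate (2,3-trans; drawn 3,4-trans, C4 epimer equally usable) | CC(C)=CCc1cc([C@H]2Oc3c(cc(CC=C(C)C)c(OCOC)c3CC=C(C)C)[C@@H](OC)[C@@H]2OC(C)=O)ccc1OCOC | intermediate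
16 | (2R,3S,4R)-4-methoxy-7-(methoxymethoxy)-2-[4-(methoxymethoxy)-3-prenylphenyl]-6,8-diprenylchroman-3-ol | CC(C)=CCc1cc([C@H]2Oc3c(cc(CC=C(C)C)c(OCOC)c3CC=C(C)C)[C@@H](OC)[C@@H]2O)ccc1OCOC | intermediate
17 | (2R,3S,4R)-7-(methoxymethoxy)-2-[4-(methoxymethoxy)-3-prenylphenyl]-6,8-diprenylchroman-3,4-diol (C4 epimer equally usable) | CC(C)=CCc1cc([C@H]2Oc3c(cc(CC=C(C)C)c(OCOC)c3CC=C(C)C)[C@@H](O)[C@@H]2O)ccc1OCOC | intermediate
18 | (2R,3R)-3-hydroxy-7-(methoxymethoxy)-2-[4-(methoxymethoxy)-3-prenylphenyl]-6,8-diprenylchroman-4-one | CC(C)=CCc1cc([C@H]2Oc3c(cc(CC=C(C)C)c(OCOC)c3CC=C(C)C)C(=O)[C@@H]2O)ccc1OCOC | intermediate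
19 | lespeflorin B3, (2R,3R)-3,7-dihydroxy-2-(4-hydroxy-3-prenylphenyl)-6,8-diprenylchroman-4-one | CC(C)=CCc1cc([C@H]2Oc3c(cc(CC=C(C)C)c(O)c3CC=C(C)C)C(=O)[C@@H]2O)ccc1O | target

**Totals.** Total step count: 13. Longest linear sequence: 10 steps (steps 4–13, from 3-bromo-4-hydroxybenzaldehyde 6); the A-ring branch (steps 1–3) joins at step 9.

**Steps most likely to fail**

1. Step 9 (proposed new method). The enol ester may be too weak a nucleophile for the strongly stabilised methoxy quinone methide. It may also add with the opposite orientation, and the chiral acid may give poor facial selectivity. Acyl transfer to the phenol, attack by prenyl alkenes and acid-induced chroman formation would further drain material. The fallback abandons the cycloaddition for the established chalcone-epoxide route to trans-dihydroflavonols; it sets out from 5 (with 8 as B-ring partner) and comes back to the route at 19.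
   - MOM protection of the remaining phenol (MOMCl, NaH, DMF) should give 2,4-bis(methoxymethoxy)-3,5-diprenylbenzaldehyde F1.
   - Addition of MeMgBr should give racemic 1-[2,4-bis(methoxymethoxy)-3,5-diprenylphenyl]ethanol F2, and MnO2 oxidation the acetophenone 1-[2,4-bis(methoxymethoxy)-3,5-diprenylphenyl]ethanone F3.
   - Claisen–Schmidt condensation with 8 (KOH, EtOH) should give the (E)-chalcone F4.
   - Juliá–Colonna epoxidation (poly-L-leucine, urea–H2O2, DBU, THF) is nucleophilic and should ignore the prenyl alkenes, giving the (2R,3S)-epoxy ketone F5.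
   - HCl/MeOH then removes the three MOM groups, and the freed 2'-phenol should open the epoxide at the benzylic carbon with inversion (6-endo), giving 19 directly.

2. Step 12. Over-oxidation (glycol cleavage, or dehydrogenation towards the flavonol) and incomplete discrimination between the two carbinols are the likely failure modes. The fallback removes the selectivity problem by protection; it sets out from 16 and comes back at 18.
   - Silylation (TBSOTf, 2,6-lutidine, CH2Cl2, −78 °C) should give the 3-O-tert-butyldimethylsilyl-4-methoxyflavan F6.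
   - The same mild aqueous acid as in step 11 should give the 3-O-silyl flavan-4-ol F7.
   - Dess–Martin periodinane (NaHCO3, CH2Cl2) should give the 3-silyloxyflavanone F8.
   - HF·pyridine in THF should release 18.

3. Step 3. Allyl transposition during transmetalation (coupling at the γ terminus to give reverse-prenyl groups) and stalling after the first coupling at the hindered C3 iodide between two oxygens are the risks. The fallback separates C–C coupling from the prenyl substitution pattern; it sets out from 3 and comes back at 5.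
   - Twofold Suzuki–Miyaura allylation with allylboronic acid pinacol ester (Pd(dppf)Cl2, K2CO3, THF/H2O), where α and γ attack give the same product, should give 3,5-diallyl-2-hydroxy-4-(methoxymethoxy)benzaldehyde F9.
   - Olefin cross-metathesis with excess 2-methyl-2-butene (Grubbs second-generation catalyst, CH2Cl2, 40 °C) should convert both allyl groups into prenyl groups, giving 5.

**Further compounds**

F1 | step 9 | 2,4-bis(methoxymethoxy)-3,5-diprenylbenzaldehyde | O=Cc1cc(CC=C(C)C)c(OCOC)c(CC=C(C)C)c1OCOC
F2 | step 9 | 1-[2,4-bis(methoxymethoxy)-3,5-diprenylphenyl]ethanol (racemic) | CC(O)c1cc(CC=C(C)C)c(OCOC)c(CC=C(C)C)c1OCOC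
F3 | step 9 | 1-[2,4-bis(methoxymethoxy)-3,5-diprenylphenyl]ethanone | CC(=O)c1cc(CC=C(C)C)c(OCOC)c(CC=C(C)C)c1OCOC
F4 | step 9 | (E)-1-[2,4-bis(methoxymethoxy)-3,5-diprenylphenyl]-3-[4-(methoxymethoxy)-3-prenylphenyl]prop-2-en-1-one | O=C(/C=C/c1ccc(OCOC)c(CC=C(C)C)c1)c1cc(CC=C(C)C)c(OCOC)c(CC=C(C)C)c1OCOC
F5 | step 9 | [2,4-bis(methoxymethoxy)-3,5-diprenylphenyl]{(2R,3S)-3-[4-(methoxymethoxy)-3-prenylphenyl]oxiran-2-yl}methanone | O=C(c1cc(CC=C(C)C)c(OCOC)c(CC=C(C)C)c1OCOC)[C@@H]1O[C@H]1c1ccc(OCOC)c(CC=C(C)C)c1
F6 | step 12 | tert-butyl{[(2R,3S,4R)-4-methoxy-7-(methoxymethoxy)-2-[4-(methoxymethoxy)-3-prenylphenyl]-6,8-diprenylchroman-3-yl]oxy}dimethylsilane | CC(C)=CCc1cc([C@H]2Oc3c(cc(CC=C(C)C)c(OCOC)c3CC=C(C)C)[C@@H](OC)[C@@H]2O[Si](C)(C)C(C)(C)C)ccc1OCOC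
F7 | step 12 | (2R,3S,4R)-3-(tert-butyldimethylsilyloxy)-7-(methoxymethoxy)-2-[4-(methoxymethoxy)-3-prenylphenyl]-6,8-diprenylchroman-4-ol | CC(C)=CCc1cc([C@H]2Oc3c(cc(CC=C(C)C)c(OCOC)c3CC=C(C)C)[C@@H](O)[C@@H]2O[Si](C)(C)C(C)(C)C)ccc1OCOC
F8 | step 12 | (2R,3R)-3-(tert-butyldimethylsilyloxy)-7-(methoxymethoxy)-2-[4-(methoxymethoxy)-3-prenylphenyl]-6,8-diprenylchroman-4-one | CC(C)=CCc1cc([C@H]2Oc3c(cc(CC=C(C)C)c(OCOC)c3CC=C(C)C)C(=O)[C@@H]2O[Si](C)(C)C(C)(C)C)ccc1OCOC
F9 | step 3 | 3,5-diallyl-2-hydroxy-4-(methoxymethoxy)benzaldehyde | O=Cc1cc(CC=C)c(OCOC)c(CC=C)c1O
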